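The constants used here are made up; no experiment stands behind them.

A ratio of 0.58 at the start of dawn, substrate into intermediate against substrate into side product, is the number to watch: you are splitting one substrate between two paths.

    second reagent + intermediate → target (k1 = 1.15 M⁻¹ s⁻¹)
    substrate + partner → intermediate (k2 = 0.203 M⁻¹ s⁻¹)
    substrate + second reagent → side product (k3 = 0.573 M⁻¹ s⁻¹)

| flask | substrate | partner | second reagent | time |
|---|---|---|---|---|
| dawn | 0.44 M | 1.30 equiv | 0.800 equiv | 20 s |
| autumn | 0.44 M | 1.30 equiv | 1.20 equiv | 20 s |
| winter | 0.44 M | 1.30 equiv | 2.00 equiv | 20 s |

1. amount of target at the end, in percent of the substrate charged for dawn, autumn, winter, in this order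
2. the course of these numbers from the first flask to the last (hardly changes / falls all the way / rises, then falls / rises all the way / falls, then rises)

- "hardly changes" means that all values lie within two and a half points (for a concentration: within two and a half percent of the largest)
- run time (dawn): 20 s

**The ladder.** Take dawn at its charged concentrations. On the lowest rung, the final step halves the intermediate in 1.7 s, faster than the side path halves the substrate, in 3.4 s. The partner path comes next and needs 6.0 s. Both paths together halve the substrate in 2.18 s, well inside the run of 20 s. So I reckon the split as finished by the end, and what counts is how it divides.

**The share.** Call f, the branch share, the rate on the partner path over the sum of the rates on both paths, at the charged concentrations. For dawn, f is 36.5%, and it falls to 27.7% in autumn and 18.7% in winter.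

**The cap.** Each substrate costs one second reagent on either path, provided its intermediate goes on to target. So the reagent left for target is the charge minus the side path's part, 1 − f. In dawn that gives 16.5%, below the share, and this cap is my figure. In autumn and winter, charges of 1.20 equiv and 2.00 equiv cover the substrate, so the shares stand. My row therefore rises, then falls. Partner is drawn by one step and second reagent by two, so the ratio should drift upward during the run, and I take my figures as low.

**Forecast and result.** The forecast, higher than my row at each flask, gives 30%, 32% and 22.5%, rises, then falls: “the yield peaks near 1.2 equiv”. The flasks give 29.0%, 32.1% and 21.9%, rises, then falls.

**The share again.** In dawn, target plus intermediate reach 47.1% at the end, above the share of 36.5% reckoned for the start. The ratio has drifted from 0.58 to 2.29 by 10.0 s, with 17.6% of dawn's second reagent left. In winter, 50.0% of the second reagent remains at the end, and the target of 21.9% stands above the share of 18.7% reckoned for the start. The side path is the main reason winter's target stands so low: the winter run without it gives 73.4%.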